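(The runs were generated by integration for an exercise, and the scatter is random.)

Moles of product per mole of catalyst charged: that is the unit in which two chemists dispute the amber flask.

common to all: substrate 0.50 M; free catalyst 1 mol%

|  | partner | temperature | remark | time |
|---|---|---|---|---|
| amber | 0.70 equiv | 25 °C | the very flask that is asked about, followed so far |  |
| teal | 0.70 equiv | 31 °C | run made earlier |  |
| flask | 0.700 equiv | 25 °C |  | 8.0 d |

| amber: time / d | amber: product / % | teal: time / d | teal: product / % |
|---|---|---|---|
| 0.417 | 12.9 | 0.417 | 13.2 |
| 1.25 | 21.4 | 1.25 | 21.0 |
| 2.00 | 20.7 | 2.00 | 19.1 |
| 3.00 | 22.7 | 3.00 | 21.1 |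
| 5.00 | 22.3 | 5.00 | 20.0 |

(readings scatter by 1 percentage point)

- eta: change nothing and wait 2.5 d more
- zeta: at 8.0 d take out 90% of the product then present, then wait 2.5 d
- theta: at 8.0 d add free catalyst, 100% of the amount charged, then wait 2.5 d
- epsilon: at 8.0 d raise the temperature by 15 K, then wait 2.5 d
- delta: at 8.0 d add partner, 100% of the amount charged, then wait 2.5 d

- removed product is counted in
- additions bring no volume worth counting

1. product, in percent of the substrate first charged, at 8.0 d
2. the option that brings most further product ("none" if no option brings more than 2 percentage points) (eta / zeta / theta / epsilon / delta / none)
3. product present, with what was taken out counted in, in percent of the substrate first charged, after eta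
4. product present, with what was taken out counted in, in percent of the substrate first charged, after theta

Amber is the flask asked about; teal is its warmer twin. Over its last 4 readings amber averages 21.8%, and teal averages 20.3%, which is lower. Their first readings, 12.9% and 13.2%, lie within the scatter.

The first chemist sees a balance: “A plateau that falls with temperature points to an exothermic equilibrium”. The forecast is that chemist's: 22% now, 22% after eta, 22.2% after theta (range 21% to 27%), and delta as best.

The second chemist, whose reckoning is mine, sees a catalyst that stops working. The same readings fit this view, so the quantity to carry is N, the turnover number, the product made per catalyst charged before activity ends. Amber gives 21.8.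

Now compare rates at one moment. Each catalyst either turns once more or dies, and its turning goes with substrate times partner. At the plateau, if product took both one for one, 78.2% of the substrate and 68.9% of the partner remain, so a fresh charge works in a poorer flask than the first did. If dying also needs substrate, substrate cancels and the fresh charge is worth N times the partner share, 15 percentage points. If not, both shares count, giving 12 points. Amber's reading at 2.00 d, a time shorter than the wait of 2.5 d, was already 20.7% against that average of 21.8%. So I expect theta to end between 33.8% and 36.8%, and delta to bring nothing beyond the scatter.

The flask gives 23.0% at 8.0 d and 23.0% after eta, both inside the forecast's ranges, and at 80.0 d it still stands at 23.0%. Both chemists expected this flat line, so these numbers do not part their views. But theta is best: it ends at 36.8%, a gain of 14 points, while delta gains 0 points, with free catalyst at 0.00848% of its charge at 8.00 d.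

    substrate + partner + free catalyst → free catalyst + product (k = 0.00330 L² mol⁻² s⁻¹, Ea = 48.0 kJ mol⁻¹)
    substrate + free catalyst → spent catalyst A (k = 3.30 × 10⁻⁵ L mol⁻¹ s⁻¹, Ea = 62.0 kJ mol⁻¹)
    2 free catalyst → spent catalyst B (k = 8.30 × 10⁻⁴ L mol⁻¹ s⁻¹, Ea = 60.0 kJ mol⁻¹)
    (constants at 25 °C)

N times the partner share gave 15 points against that gain of 14 points. Scaled to the neighbouring flask with 1.80 equiv of partner, N gives 56.0%, and that flask stands at 57.1%.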